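- I had to choose between the alder and ash recipes on one figure: the share of target among the three products.

all flasks: coupling partner 0.324 M
- amber: starting material 0.31 M; run made earlier
- blue: starting material 0.80 M; run made earlier
- alder: starting material 0.25 M; time 8.0 min
- ash: starting material 0.54 M; time 30 min

| run | time / min | target / % | side product A / % |
|---|---|---|---|
| amber | 1.00 | 27 | 1 |
| amber | 3.00 | 37 | 2 |
| amber | 5.00 | 39 | 4 |
| amber | 8.00 | 41 | 8 |
| amber | 12.0 | 41 | 7 |
| amber | 15.0 | 41 | 6 |
| blue | 2.50 | 28 | 0 |
| blue | 5.00 | 27 | 0 |
| blue | 8.00 | 29 | 2 |
| blue | 10.0 | 28 | 0 |
| blue | 12.0 | 25 | 0 |
| blue | 15.0 | 27 | 4 |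

(each reading ± 1.5 percentage points)

1. which one finishes higher in share of target in all that became target or side product A or side product B ("neither" within 2 percentage points) (alder / ash / neither)
2. share of target in all that became target or side product A or side product B, alder
3. share of target in all that became target or side product A or side product B, ash

- percentages count the starting material that a species holds: one side product B counts as two
- on the list of suspects stand: starting material <-> intermediate A; starting material + coupling partner -> target; starting material <-> intermediate B; coupling partner + intermediate B -> side product A; 2 coupling partner -> homo dimer; starting material + intermediate A -> side product B; intermediate A -> decomposed reagent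

- From above: side product B was not read in either run, so I set it to nil. That gives my ceiling share, target over target plus side product A, and it stood at 87.2 % in the amber run at 15.0 min.
- The blue run's last reading gave 87.1 %, but that rests on one side product A reading of 4 %, and the others ran from 0 % to 2 %. Summed over its six readings, blue gave 96.5 %, so its ceiling read higher than amber's.
- From below: if side product B held everything unseen, the share would equal the target yield, 41 % in amber.
- In ash, coupling partner is the limiting reagent, with 0.324 M against 0.54 M of starting material. Target reached 0.127 M in amber and 0.216 M in blue, so I placed the ash floor between 23.5 % and 40.0 %.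
- I could not raise that floor by hand, but the suspects offer other holders for the unseen part. I committed to the upper end for both flasks, with alder near amber's ceiling and ash between amber's and blue's. Amber's ceiling read 83.7 % at 8.00 min and 87.2 % at 15.0 min, against a margin of 2 percentage points, so I saw no ground for a winner and answered neither.
- The forecast said alder, with alder at 47 % (41 % to 55 %) and ash at 34 % (29 % to 40 %), near the floor, on “a loss second order in starting material, mainly side product B”.
- The flasks gave alder 89.0 % and ash 89.4 %, so the answer is neither.

    starting material ⇌ intermediate A (K = 0.150, k = 0.0140 s⁻¹)
    starting material + coupling partner → target (k = 0.0350 L mol⁻¹ s⁻¹)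
    starting material ⇌ intermediate B (K = 2.90, k = 0.00620 s⁻¹)
    coupling partner + intermediate B → side product A (k = 0.00700 L mol⁻¹ s⁻¹)
    2 coupling partner → homo dimer (k = 0.0250 L mol⁻¹ s⁻¹)
    starting material + intermediate A → side product B (k = 6.60 × 10⁻⁴ L mol⁻¹ s⁻¹)
    intermediate A → decomposed reagent (k = 0.00330 s⁻¹)

- In ash at 30.0 min, target 34.6 % and side product A 3.45 % give a ceiling of 90.9 %, beside amber's 87.2 %. Side product B held 0.642 % there and intermediate B 34.6 %. A neighbour of ash, charged with 0.14 M of starting material, held target 50.6 % and side product A 8.85 % at 30.0 min, which gives a ceiling of 85.1 %. Its side product B stood at 0.116 %, and its share came to 84.9 %.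

The earlier runs and the new flask were computed with made-up constants, noise included.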